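The numbers in the tables are calculated from invented constants.

Per minute is the unit I would answer you in: a share of the starting material lost each minute can be carried from one flask to the next if it holds steady. You asked for a quick number on Sunday's flask, and your hunch was that the added target will hold it back.

| flask | starting material | free catalyst | target | time |
|---|---|---|---|---|
| Tuesday's | 0.800 M | 0.0640 M |  |  |
| Wednesday's | 0.480 M | 0.0640 M |  |  |
| Friday's | 1.20 M | 0.0640 M |  |  |
| Saturday's | 0.800 M | 0.190 M |  |  |
| Sunday's | 0.800 M | 0.0640 M | 0.640 M | 61 min |

| run | time / min | [starting material] / M |
|---|---|---|
| Tuesday's run | 12 | 0.440 |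
| Tuesday's run | 24 | 0.283 |
| Tuesday's run | 37 | 0.193 |
| Tuesday's run | 49 | 0.130 |
| Tuesday's run | 61 | 0.097 |
| Wednesday's run | 12 | 0.285 |
| Wednesday's run | 24 | 0.194 |
| Wednesday's run | 37 | 0.124 |
| Wednesday's run | 49 | 0.084 |
| Wednesday's run | 61 | 0.071 |
| Friday's run | 12 | 0.647 |
| Friday's run | 24 | 0.403 |
| Friday's run | 37 | 0.257 |
| Friday's run | 49 | 0.193 |
| Friday's run | 61 | 0.143 |
| Saturday's run | 12 | 0.274 |
| Saturday's run | 24 | 0.131 |
| Saturday's run | 37 | 0.096 |
| Saturday's run | 49 | 0.065 |
| Saturday's run | 61 | 0.053 |

(readings scatter by 0.006 M)

* the power of [free catalyst] that the first rate follows, about the charge of the Tuesday's run; measure it at two percent of starting material made into target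
* the power of [starting material] that the first rate follows, about the charge of the Tuesday's run; measure it at two percent of starting material made into target (one fixed amount of target, the same in the runs compared)
* starting material in the Sunday's run at 61 min, as a share of the starting material charged

- Overall: starting material -> target, with free catalyst as catalyst.
- Constant volume, constant temperature.
- Readings of a species count what is bound in complexes too.
- An order is taken over about fifteen percent of the charge, up and down.

Tuesday's flask falls from its charge to 0.097 M in 61 min, which is 0.0346 min⁻¹ if the loss is taken as one steady pseudo-first-order constant; call that average the run constant. It hides a sag, since the first 12 min of Tuesday's flask alone give 0.0498 min⁻¹.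

Your hunch can be held against two flasks with equal catalyst, over the same stretch from 12 min to 61 min. Friday's flask reads 0.0308 min⁻¹ there and Wednesday's 0.0284 min⁻¹, although by the end Friday's has lost 1.06 M of starting material and Wednesday's 0.409 M. The two constants differ by 0.002400 min⁻¹, and one standard deviation of 0.006 M on Wednesday's last reading moves Wednesday's constant by 0.001725 min⁻¹, so this comparison does not tell a sag with the clock from a sag with the amount turned.

Sunday's flask has Tuesday's charges plus 0.640 M of target, and no earlier run was charged with target, so my own reckoning sets the target aside, keeps the run constant and commits to 12.1% left at 61 min.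

The forecast, from the same runs, differs from that: it gives 16% left, with powers 1.15 in starting material and 0.65 in free catalyst. On the sag it says: “This points to mild product inhibition or catalyst loss, but the two are not cleanly separated”.

The flask gives 12.9% left on Sunday, with powers 1.1 in starting material and 0.94 in free catalyst, and the catalyst power is where the forecast parts from it, as Saturday's first rate stands 2.6 times Tuesday's on a catalyst charge 2.97 times as large.

    free catalyst + starting material ⇌ catalyst-substrate complex, settled at all times (1.050 M⁻¹)
    catalyst-substrate complex + starting material ⇌ doubly bound catalyst, settled at all times (1.850 M⁻¹)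
    doubly bound catalyst → target + catalyst-substrate complex (1.314 min⁻¹)
    free catalyst + starting material → spent catalyst + starting material (0.1164 M⁻¹ min⁻¹)
    starting material → decomposed substrate (0.01920 min⁻¹)

The run constant's 12.1% lies 0.80 percentage points below Sunday's value, which on Sunday's charge is 0.00604 M, against a scatter of 0.006 M. Put on Friday's flask, the run constant has a quarter of the charge gone at 8.31 min, and the target made comes to a quarter of that charge at 9.23 min.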